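Assumption: "(+)-neoolivil" is taken to be exactly the isomer in the SMILES. I read it as (2R,3S,4S,5R), that is 2,3-trans/3,4-trans/4,5-trans and C2-symmetric. Lignan numbering used below: C7/C7' are the benzylic carbons (ring C2/C5), C8/C8' are ring C3/C4, and C9/C9' are the CH2OH carbons.

## Retrosynthetic overview
1. Target 13 comes from removing the silyl and benzyl groups of the all-trans tetrahydrofuran 11. This is the only ring built, and it is built last.
2. THF 11 comes from C7–O–C7' cycloetherification of the C2-symmetric 1,4-diol 10, whose 9,9'-OH groups are blocked so that no furofuran can form.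
3. Diol 10 comes from tetraol 8, which comes from diol-diester 7. Compound 7 already carries all four stereocentres.
4. Compound 7 comes from a two-fold DKR asymmetric transfer hydrogenation of the stereolabile 2,3-diaroylsuccinate 6. This is the new step.
5. Compound 6 comes from oxidative C8–C8' homocoupling of β-keto ester 5, which comes from a crossed Claisen of O-benzyl methyl vanillate 3 with tert-butyl acetate.

## Route

**Step 1**
Reactants: 1 methyl vanillate; 2 benzyl bromide
Product: 3 methyl 4-(benzyloxy)-3-methoxybenzoate
Conditions: BnBr (1.1 equiv), K2CO3, DMF, 60 °C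
Reagents that add atoms: benzyl bromide, BrCc1ccccc1
Why: Williamson etherification of the only acidic OH; no stereocentre is involved.

**Step 2**
Reactants: 3; 4 tert-butyl acetate
Product: 5 tert-butyl 3-[4-(benzyloxy)-3-methoxyphenyl]-3-oxopropanoate
Conditions: t-BuOAc (3.2 equiv), LDA (3.3 equiv), THF, −78 °C; add 3; warm to 0 °C; aq NH4Cl
Reagents that add atoms: tert-butyl acetate, CC(=O)OC(C)(C)C
Why: Crossed Claisen condensation of a non-enolisable aryl ester with excess lithium enolate, driven by deprotonation of the β-keto ester product.

**Step 3**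
Reactants: 5 (2 equiv)
Product: 6 di-tert-butyl 2,3-bis[4-(benzyloxy)-3-methoxybenzoyl]butanedioate (dl/meso mixture, stereolabile)
Conditions: NaH (1.05 equiv), THF, 0 °C; I2 (0.5 equiv), 0 °C to rt; aq Na2S2O3
Reagents that add atoms: none
Why: Classical iodine-mediated oxidative enolate homocoupling (in situ α-iodination, then displacement by a second enolate) forms the C8–C8' bond; the dl/meso ratio does not matter because both centres epimerise freely.

**Step 4 (key new step)**
Reactants: 6
Product: 7 di-tert-butyl (2R,3R)-2,3-bis{(R)-[4-(benzyloxy)-3-methoxyphenyl](hydroxy)methyl}butanedioate (C2-symmetric, syn/syn)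
Conditions: RuCl(p-cymene)[(R,R)-TsDPEN] (5 mol %), HCO2H/Et3N (1:1), CH2Cl2, 30 °C, 48 h; chromatography or recrystallisation
Reagents that add atoms: none (formic acid supplies only H)
Why: Proposed new method: a two-fold dynamic kinetic resolution by Noyori–Ikariya asymmetric transfer hydrogenation of a stereolabile 2,3-diaroylsuccinate, a substrate class on which this has not been shown. Each stereocentre of 6 is the α-carbon of a β-keto ester, so Et3N should interconvert the dl and meso forms through the enols faster than hydride transfer. The (R,R)-Ru–H/N–H catalyst adds hydride to the aryl-ketone face fixed by the arene C–H/π contact, which is the sense that gives (R)-1-arylalkanols. Of the two equilibrating α-epimers it should consume the one whose very large succinyl residue lies anti to the incoming hydride (Felkin–Anh), giving the syn (7R,8R) pair. After the first reduction, C8 is only an ester α-carbon and is frozen, while C8' stays labile until an identical second catalyst-controlled reduction, so the (R,R,R,R) C2 diol results. Stereochemical errors end up in separable non-C2 diastereomers (Horeau amplification of ee). The tert-butyl esters stop the first carbinol from lactonising, and the near-neutral 1:1 buffer suppresses hemiketal dehydration to a dihydrofuran. Closest known reaction types: ATH-DKR of α-substituted β-keto esters and amides, and ATH of 1,4-diaryl-1,4-diketones to C2-symmetric 1,4-diols.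

**Step 5**
Reactants: 7
Product: 8 (1R,2S,3S,4R)-1,4-bis[4-(benzyloxy)-3-methoxyphenyl]-2,3-bis(hydroxymethyl)butane-1,4-diol
Conditions: LiAlH4 (6 equiv), THF, 0 °C to rt; Rochelle salt work-up (no acid)
Reagents that add atoms: none
Why: Standard LiAlH4 ester reduction that touches no stereocentre (the R to S descriptor change at C8/C8' is only a CIP priority change); the non-acidic work-up avoids furofuran formation.

**Step 6**
Reactants: 8; 9 tert-butyl(chloro)diphenylsilane (TBDPSCl)
Product: 10 (1R,2S,3S,4R)-1,4-bis[4-(benzyloxy)-3-methoxyphenyl]-2,3-bis{[(tert-butyldiphenylsilyl)oxy]methyl}butane-1,4-diol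
Conditions: TBDPSCl (2.2 equiv), imidazole, CH2Cl2/DMF, 0 °C
Reagents that add atoms: TBDPSCl, CC(C)(C)[Si](Cl)(c1ccccc1)c1ccccc1
Why: Sterically controlled silylation of the two primary OH groups over the hindered secondary benzylic ones, which removes the nucleophiles that would otherwise give the pinoresinol-type 7,9'-rings.

**Step 7**
Reactants: 10
Product: 11 (2R,3S,4S,5R)-2,5-bis[4-(benzyloxy)-3-methoxyphenyl]-3,4-bis{[(tert-butyldiphenylsilyl)oxy]methyl}oxolane
Conditions: MsCl (1.2 equiv), Et3N (3 equiv), CH2Cl2, 0 °C to rt
Reagents that add atoms: none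
Why: SN1 cycloetherification as used for 2,5-diaryl-THF lignans: the mono-mesylate ionises to a p-alkoxybenzyl (quinoid) cation and is captured by the other carbinol oxygen, whose own centre is untouched; closure with the aryl anti to the adjacent CH2OTBDPS restores the R configuration and gives the all-trans ring.

**Step 8**
Reactants: 11
Product: 12 {(2R,3S,4S,5R)-2,5-bis[4-(benzyloxy)-3-methoxyphenyl]oxolane-3,4-diyl}dimethanol
Conditions: TBAF (3 equiv), THF, rt
Reagents that add atoms: none
Why: Fluoride desilylation, run while the phenols are still benzylated so that no phenoxide or quinone methide ring-opening can occur.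

**Step 9**
Reactants: 12
Product: 13 (+)-neoolivil, (2R,3S,4S,5R)-2,5-bis(4-hydroxy-3-methoxyphenyl)-3,4-bis(hydroxymethyl)oxolane
Conditions: H2 (1 atm), 10% Pd/C, EtOAc/EtOH, rt; stop at full conversion (about 1–2 h)
Reagents that add atoms: none
Why: Neutral hydrogenolysis of aryl benzyl ethers is much faster than cleavage of the ring benzylic C–O bonds; the absence of acid or base means no epimerisation and no rearrangement to furofuran or cyclolignan.

## Compound list
1 | methyl vanillate | COC(=O)c1ccc(O)c(OC)c1 | starting material
2 | benzyl bromide | BrCc1ccccc1 | starting material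
3 | methyl 4-(benzyloxy)-3-methoxybenzoate | COC(=O)c1ccc(OCc2ccccc2)c(OC)c1 | intermediate
4 | tert-butyl acetate | CC(=O)OC(C)(C)C | starting material
5 | tert-butyl 3-[4-(benzyloxy)-3-methoxyphenyl]-3-oxopropanoate | CC(C)(C)OC(=O)CC(=O)c1ccc(OCc2ccccc2)c(OC)c1 | intermediate
6 | di-tert-butyl 2,3-bis[4-(benzyloxy)-3-methoxybenzoyl]butanedioate (stereolabile mixture) | CC(C)(C)OC(=O)C(C(=O)c1ccc(OCc2ccccc2)c(OC)c1)C(C(=O)OC(C)(C)C)C(=O)c1ccc(OCc2ccccc2)c(OC)c1 | intermediate
7 | di-tert-butyl (2R,3R)-2,3-bis{(R)-aryl(hydroxy)methyl}butanedioate, aryl = 4-BnO-3-MeO-C6H3 | COc1cc(ccc1OCc1ccccc1)[C@H](O)[C@H](C(=O)OC(C)(C)C)[C@@H](C(=O)OC(C)(C)C)[C@@H](O)c1ccc(OCc2ccccc2)c(OC)c1 | intermediate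
8 | (1R,2S,3S,4R)-tetraol | COc1cc(ccc1OCc1ccccc1)[C@H](O)[C@H](CO)[C@@H](CO)[C@@H](O)c1ccc(OCc2ccccc2)c(OC)c1 | intermediate
9 | TBDPSCl | CC(C)(C)[Si](Cl)(c1ccccc1)c1ccccc1 | starting material
10 | (1R,2S,3S,4R)-9,9'-bis-O-TBDPS 1,4-diol | COc1cc(ccc1OCc1ccccc1)[C@H](O)[C@H](CO[Si](c1ccccc1)(c1ccccc1)C(C)(C)C)[C@@H](CO[Si](c1ccccc1)(c1ccccc1)C(C)(C)C)[C@@H](O)c1ccc(OCc2ccccc2)c(OC)c1 | intermediate
11 | (2R,3S,4S,5R) all-trans THF, bis-TBDPS, bis-Bn | COc1cc(ccc1OCc1ccccc1)[C@@H]1O[C@@H](c2ccc(OCc3ccccc3)c(OC)c2)[C@H](CO[Si](c2ccccc2)(c2ccccc2)C(C)(C)C)[C@H]1CO[Si](c1ccccc1)(c1ccccc1)C(C)(C)C | intermediate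
12 | di-O-benzyl-neoolivil | COc1cc(ccc1OCc1ccccc1)[C@@H]1O[C@@H](c2ccc(OCc3ccccc3)c(OC)c2)[C@H](CO)[C@H]1CO | intermediate
13 | (+)-neoolivil | COc1cc([C@@H]2O[C@@H](c3ccc(O)c(OC)c3)[C@H](CO)[C@H]2CO)ccc1O | target

## Totals
Total steps: 9. Longest linear sequence: 9.

## Three steps most likely to fail

1. **Step 4 (proposed new double DKR-ATH).**
   - Risks:
     - The hindered, electron-rich ketones may reduce slowly.
     - The DKR may be anti- rather than syn-selective, which would give the wrong absolute sense at C8.
     - The second reduction may be mismatched with the first-formed half.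
     - The γ-hydroxy-ketone hemiketal may dehydrate to a dihydrofuran.
   - Fallback (known chemistry, auxiliary control):
     - Run an Evans syn-aldol (Bu2BOTf, i-Pr2NEt) of (R)-4-benzyl-3-(pent-4-enoyl)oxazolidin-2-one with O-benzylvanillin to set C7/C8.
     - Protect the carbinol as a silyl ether, reduce with LiBH4, cleave the alkene with OsO4/NaIO4, and oxidise the lactol to the β-substituted γ-butyrolactone.
     - Perform an LDA aldol with O-benzylvanillin, which adds trans to the β-substituent and sets C8'.
     - Reduce with LiAlH4 and protect the primary OH groups with TBDPS to rejoin the route at 10.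
     - The C7' epimers converge through the SN1 closure of Step 7, with acid equilibration to the all-trans ring if needed.

2. **Step 7 (cycloetherification).**
   - Risks:
     - Partial SN2 closure would give the 2,5-cis isomer.
     - Friedel–Crafts capture of the cation would give an aryltetralin.
     - Bis-mesylation or chloride formation may compete.
   - Fallback:
     - Change the reactive intermediate and the step order.
     - Hydrogenolyse the benzyl ethers of 10 first.
     - Close the ring through the neutral p-quinone methide generated from the free p-hydroxybenzyl alcohol (mild PPTS or warming).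
     - This oxa-Michael closure is reversible, so it proceeds under thermodynamic control toward the all-trans THF.
     - Finish with AcOH-buffered TBAF.

3. **Step 3 (oxidative homocoupling of the bulky tert-butyl β-keto ester).**
   - Risks:
     - The yield may be low.
     - Over-oxidation may give the diaroyl-fumarate or -maleate.
     - α-Iodide may remain unreacted.
   - Fallback:
     - Invert the bond-forming logic and make C7–C8 and C7'–C8' instead of C8–C8'.
     - Do this by double Claisen acylation of the bis-lithium enolate of di-tert-butyl succinate (2.2 equiv LDA) with 4-(benzyloxy)-3-methoxybenzoyl chloride or the acyl imidazolide.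
     - This gives the same compound 6.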